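**Strategy**

The dioxane ring is cut at the aryl–oxygen bond between C5 of ring A and the oxygen on C7'. The two aryl–oxygen bonds of the dioxane (C4–O and C5–O) are the only ring bonds to heteroatoms that do not end at a stereocentre; C4–O comes from the bromovanillin phenol, so C5–O can be closed last while C7' and C8' stay untouched. One palladium-catalysed intramolecular etherification of C5–Br by the C7' hydroxyl therefore converts the open-chain syn (7'S,8'S) pair, set by a glycolate aldol, into the trans ring. The precursor is the C7' alcohol whose C8' oxygen carries the 2-bromo-6-methoxyaryl ring A, with O9' tritylated, the ring B phenol as MOM ether and C1 as a dioxolane.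

Key step: step 8

**Remarks on the chemistry (assumptions)**

- Numbering: ring A is C1 (side-chain carbon), C3 (OMe), C4 and C5 (the two dioxane oxygens). C7' is the benzylic carbon bearing ring B, C8' bears C9'H2–O9', and O7', O8' are the oxygens on C7', C8'.
- O9' is masked as a trityl ether, not a silyl ether. O7' and O9' are both β to O8', so a silyl group that hopped to the C7' alkoxide under hot carbonate would free O9' to close an isomeric six-membered ring onto the same C5–Br. Trityl cannot migrate and leaves in the same acid step as the dioxolane and the MOM group.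
- The racemic ligand is used in step 8, since no stereocentre is formed there.

**Route**

Step 1
Reactants: 1 (R)-4-benzyl-2-oxazolidinone; 2 bromoacetyl bromide
Product: 4 (R)-4-benzyl-3-(bromoacetyl)oxazolidin-2-one, via N-lithio oxazolidinone 3 (not isolated)
Conditions: n-BuLi (1.0 equiv), THF, −78 °C; then BrCH2COBr (1.1 equiv), −78 → 0 °C
Reagents that add atoms: n-butyllithium, [Li]CCCC (its lithium stays in intermediate 3 only)
Why: N-acylation of a lithiated oxazolidinone by an acid bromide is the standard entry to N-haloacetyl imides; the acyl bromide reacts far faster than the alkyl bromide and the auxiliary stereocentre is not involved.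

Step 2
Reactants: 5 5-bromovanillin
Product: 6 2-bromo-4-(1,3-dioxolan-2-yl)-6-methoxyphenol
Conditions: HOCH2CH2OH (4 equiv), TsOH·H2O (cat.), toluene, reflux, Dean–Stark; Et3N quench
Reagents that add atoms: ethylene glycol, OCCO
Why: acid-catalysed acetalisation driven by azeotropic removal of water masks the C1 aldehyde against the enolate and hydride steps and keeps ring A electron-rich.

Step 3
Reactants: 6 2-bromo-4-(1,3-dioxolan-2-yl)-6-methoxyphenol; 4 (R)-4-benzyl-3-(bromoacetyl)oxazolidin-2-one
Product: 7 (R)-4-benzyl-3-{[2-bromo-4-(1,3-dioxolan-2-yl)-6-methoxyphenoxy]acetyl}oxazolidin-2-one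
Conditions: K2CO3 (1.5 equiv), acetone, rt
Reagents that add atoms: none
Why: Williamson ether synthesis (SN2 of the phenoxide on an α-bromo carbonyl carbon) forms the C4–O8' bond; the very reactive α-bromo imide lets the hindered, weakly basic phenoxide alkylate at room temperature, where imide and acetal are stable.

Step 4
Reactants: 8 vanillin
Product: 9 3-methoxy-4-(methoxymethoxy)benzaldehyde
Conditions: MOMCl, iPr2NEt, CH2Cl2, 0 °C → rt
Reagents that add atoms: chloromethyl methyl ether, COCCl
Why: O-alkylation of the phenol with a chloromethyl ether (MOM protection) gives an aldehyde partner with no acidic proton, stable to boron enolates, hydride and hot carbonate.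

Step 5
Reactants: 7 (R)-4-benzyl-3-{[2-bromo-4-(1,3-dioxolan-2-yl)-6-methoxyphenoxy]acetyl}oxazolidin-2-one; 9 3-methoxy-4-(methoxymethoxy)benzaldehyde
Product: 12 syn-aldol adduct (R)-4-benzyl-3-[(2R,3S)-2-(2-bromo-4-(1,3-dioxolan-2-yl)-6-methoxyphenoxy)-3-hydroxy-3-(3-methoxy-4-(methoxymethoxy)phenyl)propanoyl]oxazolidin-2-one, via boron Z-enolate 10 (not isolated), via boron aldolate 11 (not isolated)
Conditions: Bu2BOTf (1.2 equiv), Et3N (1.4 equiv), CH2Cl2, −78 → 0 °C; then 9 (1.2 equiv), −78 → 0 °C; then pH 7 buffer, MeOH, 30% H2O2, 0 °C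
Reagents that add atoms: dibutylboron triflate, CCCCB(CCCC)OS(=O)(=O)C(F)(F)F (its boron stays in intermediates 10 and 11 only)
Why: Evans syn aldol of a glycolate imide: soft enolisation gives the Z boron enolate, which adds through a closed chair (Zimmerman–Traxler) transition state in which the benzyl group of the (R)-auxiliary shields one enolate face, so C8' and C7' are formed together as the syn (2R,3S) adduct, which is the (7'S,8'S) series once C9' is reduced.

Step 6
Reactants: 12 syn-aldol adduct
Product: 13 (1S,2S)-2-[2-bromo-4-(1,3-dioxolan-2-yl)-6-methoxyphenoxy]-1-[3-methoxy-4-(methoxymethoxy)phenyl]propane-1,3-diol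
Conditions: LiBH4 (2.5 equiv), MeOH (2.5 equiv), THF, 0 °C → rt
Reagents that add atoms: none
Why: reductive cleavage of the N-acyl oxazolidinone by borohydride at the exocyclic carbonyl gives the C9' primary alcohol and returns the auxiliary, while aryl bromide, acetal and MOM ether are inert; the C8' descriptor changes from R to S only because C9' drops in priority, with no change in geometry.

Step 7
Reactants: 13 (1S,2S)-diol
Product: 14 (1S,2S)-2-[2-bromo-4-(1,3-dioxolan-2-yl)-6-methoxyphenoxy]-1-[3-methoxy-4-(methoxymethoxy)phenyl]-3-(trityloxy)propan-1-ol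
Conditions: TrCl (1.2 equiv), Et3N, DMAP (cat.), CH2Cl2, rt
Reagents that add atoms: trityl chloride, ClC(c1ccccc1)(c1ccccc1)c1ccccc1
Why: tritylation (O-alkylation by the trityl cation) is selective for the primary hydroxyl on steric grounds and leaves O7'–H as the only free nucleophile, under a base-stable group that cannot migrate.

Step 8
Reactants: 14 (1S,2S)-trityl ether with free C7' hydroxyl and C5–Br
Product: 15 (2S,3S)-6-(1,3-dioxolan-2-yl)-8-methoxy-3-[3-methoxy-4-(methoxymethoxy)phenyl]-2-(trityloxymethyl)-2,3-dihydro-1,4-benzodioxine (trans; 7'S,8'S)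
Conditions: Pd(OAc)2 (5 mol%), rac-2-(di-tert-butylphosphino)-1,1'-binaphthyl (6 mol%), Cs2CO3 (1.5 equiv), toluene, 80 °C
Reagents that add atoms: none
Why: Zerovalent palladium, formed in the flask from Pd(OAc)2 and the phosphine, inserts into C5–Br; carbonate then delivers the C7' alkoxide to divalent palladium and C–O reductive elimination from the seven-membered palladacycle releases the ether and the catalyst. The closest known reaction type is the palladium-catalysed intramolecular O-arylation of secondary alcohols with aryl bromides (Buchwald–Hartwig-type etherification), which is established for 1,4-benzodioxanes and leaves the carbinol configuration intact. The dioxane closes in a 6-exo mode at the arene carbon C5, the C–Br bond lying outside the new ring. No stereocentre is created: the C7'–O and C8'–O bonds are never broken, so the syn (7'S,8'S) chain passes with retention into the trans ring, where aryl and CH2OTr sit diequatorial. The step needs reductive elimination to outrun β-hydride loss from C7' (aryl ketone plus hydrodebromination), which the bulky, electron-rich binaphthyl phosphine and the favourable six-membered closure secure. It also needs O7' to be the only nucleophile, which the trityl ether on O9', the MOM ether on ring B and the electron-rich, acetal-bearing ring A (no Smiles-type aryl shift) secure.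

Step 9
Reactants: 15 protected trans-benzodioxane
Product: 16 (2S,3S)-3-(4-hydroxy-3-methoxyphenyl)-2-(hydroxymethyl)-8-methoxy-2,3-dihydro-1,4-benzodioxine-6-carbaldehyde
Conditions: 3 M aq. HCl, THF (1:2), 45 °C
Reagents that add atoms: water, O
Why: acid hydrolysis removes the three acid-labile groups in one operation (dioxolane to aldehyde, trityl ether to alcohol, MOM ether to phenol) before the acid-sensitive enal exists; the benzodioxane resists dilute aqueous acid, and any reversible ionisation at C7' would reclose to the more stable trans ring with C8' unchanged.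

Step 10
Reactants: 16 benzodioxane aldehyde; 17 (triphenylphosphoranylidene)acetaldehyde
Product: 18 (7'S,8'S)-nocomtal, (E)-3-[(2S,3S)-3-(4-hydroxy-3-methoxyphenyl)-2-(hydroxymethyl)-8-methoxy-2,3-dihydro-1,4-benzodioxin-6-yl]prop-2-enal
Conditions: 17 (1.3 equiv), THF/toluene, 75 °C
Reagents that add atoms: none
Why: Wittig reaction with a stabilised formyl ylide gives the E-enal; the ylide is too weakly basic to deprotonate the phenol or the alcohol, and the ring A aldehyde is not conjugated with the free phenol, so no protection is needed.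

**Compound list**

1 | (R)-4-benzyl-2-oxazolidinone | O=C1N[C@H](Cc2ccccc2)CO1 | starting material
2 | bromoacetyl bromide | BrCC(Br)=O | starting material
3 | N-lithio (R)-4-benzyl-2-oxazolidinone | [Li+].O=C1[N-][C@H](Cc2ccccc2)CO1 | intermediate (not isolated)
4 | (R)-4-benzyl-3-(bromoacetyl)oxazolidin-2-one | O=C(CBr)N1[C@H](Cc2ccccc2)COC1=O | intermediate
5 | 5-bromovanillin (3-bromo-4-hydroxy-5-methoxybenzaldehyde) | COc1cc(C=O)cc(Br)c1O | starting material
6 | 2-bromo-4-(1,3-dioxolan-2-yl)-6-methoxyphenol | COc1cc(C2OCCO2)cc(Br)c1O | intermediate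
7 | (R)-4-benzyl-3-{[2-bromo-4-(1,3-dioxolan-2-yl)-6-methoxyphenoxy]acetyl}oxazolidin-2-one | COc1cc(C2OCCO2)cc(Br)c1OCC(=O)N1[C@H](Cc2ccccc2)COC1=O | intermediate
8 | vanillin | COc1cc(C=O)ccc1O | starting material
9 | 3-methoxy-4-(methoxymethoxy)benzaldehyde | COCOc1ccc(C=O)cc1OC | intermediate
10 | (Z)-dibutylboron enolate of 7 (O–B and aryloxy group cis) | CCCCB(CCCC)O/C(=C\Oc1c(Br)cc(C2OCCO2)cc1OC)N1[C@H](Cc2ccccc2)COC1=O | intermediate (not isolated)
11 | dibutylboron aldolate of 12 (boron on O7') | COc1cc([C@H](OB(CCCC)CCCC)[C@@H](Oc2c(Br)cc(C3OCCO3)cc2OC)C(=O)N2[C@H](Cc3ccccc3)COC2=O)ccc1OCOC | intermediate (not isolated)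
12 | (R)-4-benzyl-3-[(2R,3S)-2-(2-bromo-4-(1,3-dioxolan-2-yl)-6-methoxyphenoxy)-3-hydroxy-3-(3-methoxy-4-(methoxymethoxy)phenyl)propanoyl]oxazolidin-2-one | COc1cc([C@H](O)[C@@H](Oc2c(Br)cc(C3OCCO3)cc2OC)C(=O)N2[C@H](Cc3ccccc3)COC2=O)ccc1OCOC | intermediate
13 | (1S,2S)-2-[2-bromo-4-(1,3-dioxolan-2-yl)-6-methoxyphenoxy]-1-[3-methoxy-4-(methoxymethoxy)phenyl]propane-1,3-diol | COc1cc([C@H](O)[C@@H](Oc2c(Br)cc(C3OCCO3)cc2OC)CO)ccc1OCOC | intermediate
14 | (1S,2S)-2-[2-bromo-4-(1,3-dioxolan-2-yl)-6-methoxyphenoxy]-1-[3-methoxy-4-(methoxymethoxy)phenyl]-3-(trityloxy)propan-1-ol (key-step precursor) | COc1cc([C@H](O)[C@@H](Oc2c(Br)cc(C3OCCO3)cc2OC)COC(c2ccccc2)(c2ccccc2)c2ccccc2)ccc1OCOC | intermediate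
15 | (2S,3S)-6-(1,3-dioxolan-2-yl)-8-methoxy-3-[3-methoxy-4-(methoxymethoxy)phenyl]-2-(trityloxymethyl)-2,3-dihydro-1,4-benzodioxine (key-step product, trans) | COc1cc([C@@H]2Oc3cc(C4OCCO4)cc(OC)c3O[C@H]2COC(c5ccccc5)(c5ccccc5)c5ccccc5)ccc1OCOC | intermediate
16 | (2S,3S)-3-(4-hydroxy-3-methoxyphenyl)-2-(hydroxymethyl)-8-methoxy-2,3-dihydro-1,4-benzodioxine-6-carbaldehyde | COc1cc([C@@H]2Oc3cc(C=O)cc(OC)c3O[C@H]2CO)ccc1O | intermediate
17 | (triphenylphosphoranylidene)acetaldehyde | O=CC=P(c1ccccc1)(c1ccccc1)c1ccccc1 | starting material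
18 | (7'S,8'S)-nocomtal | COc1cc([C@@H]2Oc3cc(/C=C/C=O)cc(OC)c3O[C@H]2CO)ccc1O | target

**Step count and risks**

Total steps: 10. Longest linear sequence: 8 steps (5 → 6 → 7 → 12 → 13 → 14 → 15 → 16 → 18; steps 2, 3, 5, 6, 7, 8, 9, 10).

Steps most likely to fail:

1. Step 8. The palladium alkoxide may lose a β-hydride from C7' faster than it eliminates the ether (aryl ketone and hydrodebromination), or oxidative addition at the electron-rich, ortho-oxygenated bromide may stall. Fallback: the C5–O bond is made by oxidation and the ring is then closed at C7'. Setting out from 14, Miyaura borylation (B2pin2, PdCl2(dppf), KOAc, 1,4-dioxane, 85 °C; acetate forms no alkoxide, so the β-hydride path is closed) should give the C5 pinacol boronate F1. NaBO3·4H2O in THF/H2O should then give the C5 phenol F2. Aqueous HCl in THF (conditions of step 9) should strip the three protecting groups and let the C5 phenol trap the C7' benzylic cation (a p-quinone methide once ring B is a free phenol). The dioxane then closes under thermodynamic control, with the fixed C8' centre directing ring B trans, and the fallback rejoins the route at 16. Control at C7' would rest on equilibrium and not on retention, so a minor cis isomer would have to be separated.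

2. Step 5. The bulky, donor-rich 2-bromo-6-methoxyphenoxy group on the enolate may erode facial or syn/anti selectivity, the boron Lewis acid may open the dioxolane, or addition to the electron-rich aldehyde may be slow. Fallback: both centres are set by reduction with dynamic kinetic resolution instead of by C–C bond formation. Setting out from 6 and 9, alkylation of 6 with ethyl bromoacetate (K2CO3, acetone) should give the aryloxyacetate F3. Its lithium enolate (LiN(iPr)2, THF, −78 °C) should add to 9 to give the racemic aldol mixture F4. Dess–Martin periodinane should oxidise it to the β-keto ester F5, whose C8' is configurationally labile. Asymmetric transfer hydrogenation (RuCl(p-cymene)[(R,R)-TsDPEN], HCO2H/Et3N) should then reduce one rapidly equilibrating enantiomer to the syn hydroxy ester F6, as is known for α-alkoxy β-keto esters. The ligand antipode is the one that delivers 7'S, expected to be (R,R) by the usual aryl ketone model. LiBH4 in THF reduces the ester and rejoins the route at 13.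

3. Step 10. The enal formed competes with the electron-rich aryl aldehyde for the ylide (second olefination to a dienal), and the polar unprotected substrate may react slowly. Fallback: a masked two-carbon ylide that cannot add twice, used before deprotection. Setting out from 15, PPTS in acetone/H2O at rt should open only the dioxolane and give the protected aldehyde F7. Wittig reaction with the ylide from (1,3-dioxolan-2-ylmethyl)triphenylphosphonium bromide (KOtBu, THF, 0 °C → rt) should give the vinyl dioxolane F8 as an E/Z mixture. 3 M aq. HCl in THF should then hydrolyse the acetal, equilibrate the enal to E and remove the trityl and MOM groups, arriving directly at 18.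

**Further compounds**

F1 | step 8 | (1S,2S)-2-[4-(1,3-dioxolan-2-yl)-2-methoxy-6-(4,4,5,5-tetramethyl-1,3,2-dioxaborolan-2-yl)phenoxy]-1-[3-methoxy-4-(methoxymethoxy)phenyl]-3-(trityloxy)propan-1-ol | COc1cc([C@H](O)[C@@H](Oc2c(B3OC(C)(C)C(C)(C)O3)cc(C3OCCO3)cc2OC)COC(c2ccccc2)(c2ccccc2)c2ccccc2)ccc1OCOC
F2 | step 8 | (1S,2S)-2-[4-(1,3-dioxolan-2-yl)-2-hydroxy-6-methoxyphenoxy]-1-[3-methoxy-4-(methoxymethoxy)phenyl]-3-(trityloxy)propan-1-ol | COc1cc([C@H](O)[C@@H](Oc2c(O)cc(C3OCCO3)cc2OC)COC(c2ccccc2)(c2ccccc2)c2ccccc2)ccc1OCOC
F3 | step 5 | ethyl [2-bromo-4-(1,3-dioxolan-2-yl)-6-methoxyphenoxy]acetate | CCOC(=O)COc1c(Br)cc(C2OCCO2)cc1OC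
F4 | step 5 | ethyl 2-[2-bromo-4-(1,3-dioxolan-2-yl)-6-methoxyphenoxy]-3-hydroxy-3-[3-methoxy-4-(methoxymethoxy)phenyl]propanoate (racemic mixture of diastereomers) | CCOC(=O)C(Oc1c(Br)cc(C2OCCO2)cc1OC)C(O)c1ccc(OCOC)c(OC)c1
F5 | step 5 | ethyl 2-[2-bromo-4-(1,3-dioxolan-2-yl)-6-methoxyphenoxy]-3-[3-methoxy-4-(methoxymethoxy)phenyl]-3-oxopropanoate (racemic, C2 labile) | CCOC(=O)C(Oc1c(Br)cc(C2OCCO2)cc1OC)C(=O)c1ccc(OCOC)c(OC)c1
F6 | step 5 | ethyl (2R,3S)-2-[2-bromo-4-(1,3-dioxolan-2-yl)-6-methoxyphenoxy]-3-hydroxy-3-[3-methoxy-4-(methoxymethoxy)phenyl]propanoate | COc1cc([C@H](O)[C@@H](Oc2c(Br)cc(C3OCCO3)cc2OC)C(=O)OCC)ccc1OCOC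
F7 | step 10 | (2S,3S)-8-methoxy-3-[3-methoxy-4-(methoxymethoxy)phenyl]-2-(trityloxymethyl)-2,3-dihydro-1,4-benzodioxine-6-carbaldehyde | COc1cc([C@@H]2Oc3cc(C=O)cc(OC)c3O[C@H]2COC(c4ccccc4)(c4ccccc4)c4ccccc4)ccc1OCOC
F8 | step 10 | (2S,3S)-6-[2-(1,3-dioxolan-2-yl)ethenyl]-8-methoxy-3-[3-methoxy-4-(methoxymethoxy)phenyl]-2-(trityloxymethyl)-2,3-dihydro-1,4-benzodioxine (E/Z mixture) | COc1cc([C@@H]2Oc3cc(C=CC4OCCO4)cc(OC)c3O[C@H]2COC(c5ccccc5)(c5ccccc5)c5ccccc5)ccc1OCOC
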